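**Plan**
- Retrosynthesis: the four phenols are masked as methyl ethers. Both C3–C1' bonds and both O1–C2 bonds are then cut together, which unfolds the two isoflavone units into one biaryl bis(2'-hydroxychalcone). Its two Cα=Cβ bonds lead back to aldol condensations and its C3'–C8 bond to a Suzuki–Miyaura coupling.
- Enabling feature: in unit 1 (bound through C3' of ring B) and in unit 2 (bound through C8 of ring A), the ring B on C3 has its oxygen at C4', para to C1'. This donor lets each ring B bridge as a phenonium ion and move from the future C2 to the future C3.
- Forward order: ring A of unit 2 is iodinated at the future C8, methylated and extended to an iodochalcone. This is joined to ring B of unit 1, and the second enone carrying ring A of unit 1 is added. Both rings C close in one flask after the double aryl shift, and demethylation follows.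
- Stereochemistry: the only stereogenic element is the C3'–C8 axis. It forms as a racemate in the coupling, and the (M) form is isolated last on a chiral stationary phase. The (E) enone geometry comes from the condensations and is consumed in the key step.

Key step: step 6

Assumption: the C3'–C8 axis, flanked by three oxygen-bearing ortho positions (C4', C7, C8a) and one hydrogen, is taken to be configurationally stable at and below room temperature, as the (M) descriptor implies; a SMILES string cannot carry this axis, so racemate and (M) form share one string and the descriptor stands in the name ((M): seen along the axis, the shorter turn from C4' of the near ring to C8a of the far ring runs counterclockwise).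

**Step 1**
Reactants: 1 resacetophenone (2,4-dihydroxyacetophenone)
Product: 2 3-iodoresacetophenone (2,4-dihydroxy-3-iodoacetophenone)
Conditions: I2 (0.4 equiv), HIO3 (0.2 equiv), EtOH/H2O, rt to 40 °C
Reagents that add atoms: iodine, [I][I]; iodic acid, OI(=O)=O
Why: Electrophilic aromatic iodination: C3 lies ortho to both hydroxyl groups and is the most nucleophilic carbon of the chelated resorcinol ring, I2/HIO3 is the established reagent pair for this 3-iodination, and because iodic acid reoxidises the iodide the exact stoichiometry delivers one iodine per arene, leaves water as the only co-product and holds back the 3,5-diiodide.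

**Step 2**
Reactants: 2 3-iodoresacetophenone
Product: 3 2-hydroxy-3-iodo-4-methoxyacetophenone
Conditions: MeI (1.1 equiv), K2CO3 (1.1 equiv), acetone, reflux
Reagents that add atoms: iodomethane, CI
Why: Williamson ether synthesis: the 2-hydroxyl is held in a hydrogen bond to the acetyl oxygen and is flanked by iodine, so with about one equivalent of MeI and a weak base only the free, more acidic 4-hydroxyl should be alkylated.

**Step 3**
Reactants: 3 2-hydroxy-3-iodo-4-methoxyacetophenone; 4 4-methoxybenzaldehyde
Product: 5 iodochalcone, (E)-1-(2-hydroxy-3-iodo-4-methoxyphenyl)-3-(4-methoxyphenyl)prop-2-en-1-one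
Conditions: KOH (50 % aq), EtOH, rt; then 1 M HCl, 0 °C
Reagents that add atoms: none
Why: Claisen–Schmidt condensation: the enolate of the methyl ketone adds to the non-enolisable aldehyde and E1cB loss of water gives the more stable (E)-enone, while the aryl iodide is inert to KOH at room temperature and the phenolate keeps the chalcone open.

**Step 4**
Reactants: 5 iodochalcone; 6 (5-formyl-2-methoxyphenyl)boronic acid
Product: 7 biaryl chalcone aldehyde, 3-{2-hydroxy-6-methoxy-3-[(E)-3-(4-methoxyphenyl)prop-2-enoyl]phenyl}-4-methoxybenzaldehyde (racemic axis)
Conditions: 6 (1.5 equiv), Pd(OAc)2 (5 mol %), SPhos (10 mol %), K3PO4 (4 equiv), toluene/H2O 10:1, 80 °C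
Reagents that add atoms: none
Why: Suzuki–Miyaura coupling: zerovalent palladium carrying the bulky, electron-rich biarylphosphine inserts into the C–I bond and copes with its two ortho oxygen substituents, aldehyde and enone are spectators, the commercial boronic acid is used in excess to offset protodeboronation, and the new C3'–C8 axis forms as a racemate.

**Step 5**
Reactants: 7 biaryl chalcone aldehyde; 8 paeonol (2-hydroxy-4-methoxyacetophenone)
Product: 9 biaryl bis(2'-hydroxychalcone) tetramethyl ether, (E)-1-(2-hydroxy-4-methoxyphenyl)-3-{3-[2-hydroxy-6-methoxy-3-((E)-3-(4-methoxyphenyl)prop-2-enoyl)phenyl]-4-methoxyphenyl}prop-2-en-1-one (racemic axis)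
Conditions: 8 (1.1 equiv), KOH (50 % aq), EtOH, rt; then 1 M HCl, 0 °C
Reagents that add atoms: none
Why: Claisen–Schmidt condensation: the enolate of 8 meets only one aldehyde and E1cB dehydration gives the second (E)-enone, while the chalcone already present rests as its unreactive phenolate under the very conditions in which it was made, and any flavanone formed from it in step 4 is reopened by KOH.

**Step 6**
Reactants: 9 biaryl bis(2'-hydroxychalcone) tetramethyl ether
Product: 11 tetra-O-methylbisoflavolin C, via bis(dimethyl acetal) 10 (not isolated)
Conditions: Tl(NO3)3·3H2O (2.4 equiv), MeOH/CH(OMe)3 1:1, rt; then 10 % aq HCl, same flask, 60 °C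
Reagents that add atoms: methanol, CO (supplies the four methoxy groups of 10; none of them remains in 11)
Why: Trivalent thallium attacks Cα of each enone as an electrophile while methanol adds to the benzylic Cβ, and as monovalent thallium departs from the weak C–Tl bond the para-methoxyaryl ring on Cβ bridges as a phenonium ion and ends on Cα, so both C3–C1' bonds form and methanol traps the two Cβ oxocarbenium ions as the bis(dimethyl acetal) 10. The closest known reaction type is the Tl(NO3)3 oxidative 1,2-aryl rearrangement of 2'-hydroxy-4-methoxychalcones to 2-aryl-3,3-dimethoxypropan-1-ones with acid cyclisation to isoflavones, applied here to two non-conjugated enones of one molecule with a little over one equivalent of oxidant for each. When HCl is added each acetal ionises, the 2'-hydroxyl attacks the oxocarbenium carbon in a 6-exo-trig closure (O1–C2 bond) and the 2-methoxyisoflavanone loses methanol to give the aromatic pyranone; ring C of unit 1 and ring C of unit 2 close in the same mode, the latter through the hydroxyl next to the biaryl bond. The two α-carbon stereocentres of 10 arise without control and vanish when C2=C3 forms, so no stereocentre remains and the racemic axis is untouched. The selectivity needed is aryl migration over attack of a 2'-hydroxyl on the thallated enone (aurone or flavone formation) and over aroyl migration; both migrating rings carry methoxy para to C1', the pattern for which this reaction class favours isoflavones, and the orthoformate removes the water of hydration so that methanol capture at Cβ outruns the phenol. Both rings A are shielded from oxidation and ring thallation by their acyl groups and by the hydrogen bond of each phenol to its carbonyl.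

**Step 7**
Reactants: 11 tetra-O-methylbisoflavolin C
Product: 12 rac-bisoflavolin C
Conditions: BBr3 (10 equiv), CH2Cl2, −78 °C to rt; then H2O, 0 °C
Reagents that add atoms: none
Why: Lewis acid cleavage of aryl methyl ethers: BBr3 binds each ether oxygen and bromide removes the methyl group by SN2 attack, a standard passage from O-methylated isoflavones to the free phenols that leaves pyranone rings and biaryl bond intact, with the excess covering the two carbonyl groups that also bind boron.

**Step 8**
Reactants: 12 rac-bisoflavolin C
Product: 13 (M)-bisoflavolin C
Conditions: preparative HPLC, amylose tris(3,5-dimethylphenylcarbamate) on silica, n-hexane/EtOH/CF3CO2H, 5–10 °C; evaporation below rt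
Reagents that add atoms: none
Why: Chromatographic resolution on a chiral stationary phase: the two atropisomers, kept apart by the oxygen-bearing ortho positions C4', C7 and C8a, bind differently in the grooves of the polysaccharide carbamate, so the (M) axis is selected rather than made, and its assignment should rest on comparing the electronic circular dichroism curve with a calculated one and with the data of the natural product.

**Compound list**
1 | resacetophenone (2,4-dihydroxyacetophenone) | CC(=O)c1ccc(O)cc1O | starting material
2 | 2,4-dihydroxy-3-iodoacetophenone | CC(=O)c1ccc(O)c(I)c1O | intermediate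
3 | 2-hydroxy-3-iodo-4-methoxyacetophenone | CC(=O)c1ccc(OC)c(I)c1O | intermediate
4 | 4-methoxybenzaldehyde | COc1ccc(C=O)cc1 | starting material
5 | (E)-1-(2-hydroxy-3-iodo-4-methoxyphenyl)-3-(4-methoxyphenyl)prop-2-en-1-one | COc1ccc(/C=C/C(=O)c2ccc(OC)c(I)c2O)cc1 | intermediate
6 | (5-formyl-2-methoxyphenyl)boronic acid | COc1ccc(C=O)cc1B(O)O | starting material
7 | 3-{2-hydroxy-6-methoxy-3-[(E)-3-(4-methoxyphenyl)prop-2-enoyl]phenyl}-4-methoxybenzaldehyde, racemic axis | COc1ccc(/C=C/C(=O)c2ccc(OC)c(-c3cc(C=O)ccc3OC)c2O)cc1 | intermediate
8 | paeonol (2-hydroxy-4-methoxyacetophenone) | COc1ccc(C(C)=O)c(O)c1 | starting material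
9 | (E,E)-biaryl bis(2'-hydroxychalcone) tetramethyl ether, racemic axis | COc1ccc(C(=O)/C=C/c2ccc(OC)c(c2)-c2c(OC)ccc(C(=O)/C=C/c3ccc(OC)cc3)c2O)c(O)c1 | intermediate
10 | bis(dimethyl acetal): both enones turned into 2-aryl-3,3-dimethoxypropan-1-one units, mixture of diastereomers, not isolated | COc1ccc(C(=O)C(C(OC)OC)c2ccc(OC)c(c2)-c2c(OC)ccc(C(=O)C(C(OC)OC)c3ccc(OC)cc3)c2O)c(O)c1 | intermediate
11 | tetra-O-methylbisoflavolin C, 7-methoxy-3-{4-methoxy-3-[7-methoxy-3-(4-methoxyphenyl)-4-oxo-4H-chromen-8-yl]phenyl}-4H-chromen-4-one, racemic axis | O=c1c(-c2ccc(OC)c(-c3c(OC)ccc4c(=O)c(-c5ccc(OC)cc5)coc34)c2)coc2cc(OC)ccc12 | intermediate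
12 | rac-bisoflavolin C | O=c1c(-c2ccc(O)c(-c3c(O)ccc4c(=O)c(-c5ccc(O)cc5)coc34)c2)coc2cc(O)ccc12 | intermediate
13 | (M)-bisoflavolin C, (M) axis C3'–C8 | O=c1c(-c2ccc(O)c(-c3c(O)ccc4c(=O)c(-c5ccc(O)cc5)coc34)c2)coc2cc(O)ccc12 | target

Total steps: 8 (seven reactions and one separation). Longest linear sequence: 8 steps, from 1 to 13.

**Steps most likely to fail**

Step 6.
- The two enones need not react at the same rate. While the slower one waits, material that has already rearranged stays exposed to trivalent thallium and to the nitric acid being released.
- Ring thallation or nitration of the anisole rings, or closure of a free 2'-hydroxyl onto a thallated enone, may then erode the double shift.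
- Fallback (from 9, back at 11): the order of events is inverted and the metal is dropped. Both rings C are closed first by oxa-Michael addition (NaOAc, EtOH, reflux) to the bis-flavanone F1. It forms as a mixture of diastereomers whose C2 stereocentres are lost in the next operation.
- PhI(OH)OTs in MeCN at reflux then attacks the enol of each flavanone at C3. Ring B moves from C2 to C3 as iodobenzene leaves, and loss of the C3 proton gives 11.
- This oxidative 2,3-aryl shift of flavanones is a known hypervalent iodine reaction and again profits from the para-methoxy groups.

Step 4.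
- The arylpalladium species is flanked by a phenolate and a methoxy group, so transmetalation may be slow. Protodeboronation of the electron-rich boronic acid and hydrodeiodination of 5 may then take over.
- Warm aqueous base may also close the 2'-hydroxychalcone to its flavanone.
- Fallback (from 5, back at 9): the phenol next to iodine is masked. MOMCl and iPr2NEt in CH2Cl2 convert 5 into the MOM-protected iodochalcone F2, which has no phenolate beside the C–I bond and cannot cyclise.
- Coupling with 6 under the catalyst of step 4 should give the MOM-protected biaryl aldehyde F3. Condensation with 8 (KOH, EtOH, rt) should give the mono-MOM bis-chalcone F4, and brief treatment with HCl in MeOH at rt frees the phenol to give 9.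

Step 8.
- Slow rotation about the axis during chromatography and evaporation may erode the enantiomeric purity. Tailing of the tetraphenol may make the two bands overlap.
- Fallback (from 12, back at 13): classical resolution through covalent diastereomers. (1S)-(−)-Camphanic chloride (5 equiv), Et3N and DMAP in CH2Cl2 acylate all four phenols to the (M)-tetracamphanate F5 and the (P)-tetracamphanate F6.
- Their bulkier ortho acyloxy groups should stiffen the axis, and they differ enough to be parted on plain silica gel or by crystallisation.
- Catalytic K2CO3 in MeOH at 0 °C then transesterifies the aryl esters of F5 and releases 13 just before use.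

**Further compounds**
F1 | step 6 | bis-flavanone, 7-methoxy-2-{4-methoxy-3-[7-methoxy-2-(4-methoxyphenyl)-4-oxochroman-8-yl]phenyl}chroman-4-one, mixture of diastereomers | O=C1CC(c2ccc(OC)c(-c3c(OC)ccc4C(=O)CC(c5ccc(OC)cc5)Oc34)c2)Oc2cc(OC)ccc12
F2 | step 4 | (E)-1-[3-iodo-4-methoxy-2-(methoxymethoxy)phenyl]-3-(4-methoxyphenyl)prop-2-en-1-one | COCOc1c(I)c(OC)ccc1C(=O)/C=C/c1ccc(OC)cc1
F3 | step 4 | 4-methoxy-3-{6-methoxy-2-(methoxymethoxy)-3-[(E)-3-(4-methoxyphenyl)prop-2-enoyl]phenyl}benzaldehyde, racemic axis | COCOc1c(-c2cc(C=O)ccc2OC)c(OC)ccc1C(=O)/C=C/c1ccc(OC)cc1
F4 | step 4 | bis-chalcone 9 with the hydroxyl next to the biaryl bond as its methoxymethyl ether, (E,E), racemic axis | COCOc1c(-c2cc(/C=C/C(=O)c3ccc(OC)cc3O)ccc2OC)c(OC)ccc1C(=O)/C=C/c1ccc(OC)cc1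
F5 | step 8 | (M)-bisoflavolin C tetrakis[(1S,4R)-camphanate] | O=c1c(-c2ccc(OC(=O)[C@@]67CC[C@@](C)(C(=O)O6)C7(C)C)c(-c3c(OC(=O)[C@@]67CC[C@@](C)(C(=O)O6)C7(C)C)ccc4c(=O)c(-c5ccc(OC(=O)[C@@]67CC[C@@](C)(C(=O)O6)C7(C)C)cc5)coc34)c2)coc2cc(OC(=O)[C@@]67CC[C@@](C)(C(=O)O6)C7(C)C)ccc12
F6 | step 8 | (P)-bisoflavolin C tetrakis[(1S,4R)-camphanate] | O=c1c(-c2ccc(OC(=O)[C@@]67CC[C@@](C)(C(=O)O6)C7(C)C)c(-c3c(OC(=O)[C@@]67CC[C@@](C)(C(=O)O6)C7(C)C)ccc4c(=O)c(-c5ccc(OC(=O)[C@@]67CC[C@@](C)(C(=O)O6)C7(C)C)cc5)coc34)c2)coc2cc(OC(=O)[C@@]67CC[C@@](C)(C(=O)O6)C7(C)C)ccc12
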